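**Plan** (prostanoid numbering: ester C1, ring C8–C12 with C9=O, C10–Br and C12–OAc, ω-chain C13–C20)
1. Cuts: C7=C8 (aldol condensation, releases the C1–C7 enal); C14=C15 (Z-selective cross-metathesis, leaves an allyl group on C12); ring bond C11–C12 (4π electrocyclisation); C9–C10 and C10–C11 (dibromocarbene, whose carbon becomes C10 and keeps one bromine); C12–OAc (acetic acid added to an ynone); C8–C9 (acetylide acylation).
2. Enabling feature: the ring C8–C9(=O)–C10(Br)=C11–C12 is a 2-bromocyclopent-2-enone whose two carbons ÎČ to the carbonyl, C11 and C12, are bonded to each other, which is the retron of a 2-bromo-3-oxypentadienyl cation closing at its termini. C11 is an unsubstituted CH and C12 is quaternary, so after closure only C11 can lose a proton (this fixes C10=C11), and the C12 acetate can be carried in as an enol acetate.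
3. Forward: acyclic ynone → (Z)-enol acetate → 2-silyloxydiene → gem-dibromocyclopropane → silver-triggered ring opening and ring closure, which forms the only ring with Br, OAc and the enone in place and expels the helper silyl group and second bromine → ω-chain by cross-metathesis → α-chain by boron aldol and elimination.
4. Stereochemistry: C12 from torquoselective conrotatory closure of an achiral cation under a chiral counter-anion; 14Z from the metathesis catalyst; 5E from the enal; 7Z from the anti aldol of the ring-constrained boron enolate followed by anti elimination.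

Key step: step 5

Assumption: the sense of induction of the chiral anion in step 5 cannot be predicted with confidence; the acid is defined as the enantiomer that a first test shows to give (S)-10.

**Step 1**
Reactants: 1 pent-1-en-4-yne; 2 N-methoxy-N-methylacetamide
Product: 4 hept-6-en-3-yn-2-one, via lithium pent-4-en-1-yn-1-ide 3 (not isolated)
Conditions: n-BuLi (1.0 equiv), THF, −78 °C; then 2, −78 to 0 °C; inverse quench into cold aq. NH4Cl
Reagents that add atoms: n-butyllithium [Li]CCCC (its lithium stands only in 3)
Why: Acylation of a lithium acetylide by a Weinreb amide stops at the ketone because the chelated tetrahedral adduct persists until the quench, and the cold, mildly acidic quench should avoid base-induced isomerisation of the skipped enynone.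

**Step 2**
Reactants: 4 hept-6-en-3-yn-2-one
Product: 5 (Z)-6-oxohepta-1,4-dien-4-yl acetate
Conditions: AcOH (5 equiv), Ph3PAuNTf2 (2 mol %), CH2Cl2, 23 °C
Reagents that add atoms: acetic acid CC(=O)O
Why: Gold-catalysed anti-hydroacyloxylation of an alkyne, in which acetic acid attacks the π-activated ynone at the carbon ÎČ to the carbonyl and protodeauration with retention should leave acetoxy and acyl cis (Z), under base-free conditions that spare the doubly activated CH2.

**Step 3**
Reactants: 5 (Z)-6-oxohepta-1,4-dien-4-yl acetate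
Product: 6 (Z)-6-[(triisopropylsilyl)oxy]hepta-1,4,6-trien-4-yl acetate
Conditions: TIPSOTf (1.2 equiv), Et3N (2 equiv), CH2Cl2, −78 to 0 °C
Reagents that add atoms: triisopropylsilyl trifluoromethanesulfonate CC(C)[Si](OS(=O)(=O)C(F)(F)F)(C(C)C)C(C)C
Why: Soft enolisation (O-silylation, then deprotonation of the silyloxocarbenium ion at the neighbouring methyl group) should give the cross-conjugated 2-silyloxydiene, as in the preparation of 2-silyloxy-4-oxy-1,3-dienes from ÎČ-oxy enones, without a free enolate that could attack the enol acetate.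

**Step 4**
Reactants: 6 (Z)-6-[(triisopropylsilyl)oxy]hepta-1,4,6-trien-4-yl acetate
Product: 7 (Z)-1-[2,2-dibromo-1-[(triisopropylsilyl)oxy]cyclopropyl]penta-1,4-dien-2-yl acetate (racemic at the cyclopropane carbon)
Conditions: PhHgCBr3 (1.1 equiv), benzene, 70 °C; product kept cold and used without delay
Reagents that add atoms: phenyl(tribromomethyl)mercury BrC(Br)(Br)[Hg]c1ccccc1
Why: Electrophilic dibromocarbene, released under neutral conditions, should add ([2+1] cycloaddition) to the most electron-rich double bond, the 1,1-disubstituted silyl enol ether, in preference to the conjugated enol acetate and the terminal alkene; the new stereocentre is racemic and is erased in step 5.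

**Step 5**
Reactants: 7 (Z)-1-[2,2-dibromo-1-[(triisopropylsilyl)oxy]cyclopropyl]penta-1,4-dien-2-yl acetate
Product: 10 (S)-1-allyl-3-bromo-4-oxocyclopent-2-en-1-yl acetate, via 2-bromo-3-silyloxypentadienyl cation 8 (not isolated), via silyl dienol ether 9 (not isolated)
Conditions: 3,3'-bis(2,4,6-triisopropylphenyl)-1,1'-binaphthyl-2,2'-diyl N-triflylphosphoramide (10 mol %; enantiomer chosen for the (S)-enone), Ag2CO3 (0.6 equiv), 4 Å MS, toluene, −20 to 23 °C, dark; then HF·pyridine, THF, 0 °C
Reagents that add atoms: none
Why: Proposed new method: the silver salt of the chiral acid abstracts bromide, the cyclopropane opens in a disrotatory sense to the 2-bromo-3-silyloxypentadienyl cation 8 held as an ion pair with the chiral anion, and 8 closes the five-membered ring in the thermal conrotatory 4π-electrocyclic (Nazarov) mode between its CH2 terminus and its acetoxy-bearing terminus. The closest known reaction type is the racemic silver-assisted ring-opening/Nazarov cascade of 1-silyloxy-2,2-dihalocyclopropanes to 2-halocyclopent-2-enones, taken together with chiral-anion control of silver-mediated halide abstractions and of BrĂžnsted acid Nazarov cyclisations; their union on an enol ester terminus is new. The one new stereocentre, the quaternary acetoxy carbon, is set by the sense of conrotation that the chiral anion imposes on the geometrically pure (Z)-enol acetate. The 2-silyloxyallyl cation left after closure can lose a proton only from the former CH2 carbon, because its other neighbour is quaternary, so the double bond is fixed next to bromine in 9, which HF·pyridine cleaves to 10 while the proton returned to the anion is taken up by Ag2CO3 to regenerate the silver salt. The step needs selective ionisation of a cyclopropane C–Br bond, secured by the silyloxy donor on the adjacent carbon, and a cation that is not over-stabilised at its oxygenated terminus, secured by the acetyl group that damps the enol oxygen lone pair.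

**Step 6**
Reactants: 10 (S)-1-allyl-3-bromo-4-oxocyclopent-2-en-1-yl acetate; 11 hept-1-ene
Product: 12 (S)-3-bromo-1-[(Z)-oct-2-en-1-yl]-4-oxocyclopent-2-en-1-yl acetate
Conditions: hept-1-ene (5 equiv), Z-selective cyclometalated Grubbs catalyst (ruthenium nitrato 2-isopropoxybenzylidene complex of the N-adamantyl-chelated N'-(2,6-diisopropylphenyl)imidazolin-2-ylidene, 5 mol %), THF, 35 °C, static vacuum
Reagents that add atoms: none
Why: Z-selective cross-metathesis of two terminal alkenes, in which the cyclometalated catalyst forms the cis-disubstituted alkene under kinetic control (14Z) and should leave the electron-poor, trisubstituted bromoenone untouched.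

**Step 7**
Reactants: 13 methyl hex-5-enoate; 14 (E)-but-2-enal
Product: 15 methyl (E)-7-oxohept-5-enoate
Conditions: (E)-but-2-enal (5 equiv), second-generation Hoveyda–Grubbs catalyst (2 mol %), CH2Cl2, 40 °C
Reagents that add atoms: none
Why: Cross-metathesis of a terminal alkene with an α,ÎČ-unsaturated aldehyde is a standard, thermodynamically E-selective route to enals (5E).

**Step 8**
Reactants: 12 (S)-3-bromo-1-[(Z)-oct-2-en-1-yl]-4-oxocyclopent-2-en-1-yl acetate; 15 methyl (E)-7-oxohept-5-enoate
Product: 17 methyl (5E,7S)-7-[(1R,5S)-5-acetoxy-3-bromo-5-[(Z)-oct-2-en-1-yl]-2-oxocyclopent-3-en-1-yl]-7-hydroxyhept-5-enoate (C7/C8 anti), via dibutylboron dienolate 16 (not isolated)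
Conditions: Bu2BOTf (1.2 equiv), i-Pr2NEt (1.5 equiv), CH2Cl2, −78 °C; then 15, −78 to −40 °C; pH 7 buffer/MeOH work-up without peroxide
Reagents that add atoms: dibutylboron trifluoromethanesulfonate CCCCB(CCCC)OS(=O)(=O)C(F)(F)F (its boron unit stands only in 16)
Why: Boron-mediated aldol addition, in which soft enolisation at C8 (the only enolisable position) gives the ring-constrained (E)-enolate, whose closed Zimmerman–Traxler transition state should give the C7/C8 anti aldol by 1,2-addition to the enal on the face away from the octenyl group; the covalent boron enolate should not expel the ÎČ-acetoxy group, and the other anti diastereomer would converge in step 9.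

**Step 9**
Reactants: 17 methyl (5E,7S)-7-[(1R,5S)-5-acetoxy-3-bromo-5-[(Z)-oct-2-en-1-yl]-2-oxocyclopent-3-en-1-yl]-7-hydroxyhept-5-enoate
Product: 19 methyl (5E,7Z,12R,14Z)-12-acetoxy-10-bromo-9-oxoprosta-5,7,10,14-tetraen-1-oate, via C7 methanesulfonate 18 (not isolated)
Conditions: MsCl (1.5 equiv), Et3N (3 equiv), CH2Cl2, −40 °C; then DBU (1.2 equiv), −40 to 0 °C
Reagents that add atoms: methanesulfonyl chloride CS(=O)(=O)Cl (its mesyl group stands only in 18)
Why: ÎČ-Elimination of the aldol mesylate, in which anti elimination from the anti aldol and, should the enolate (E1cB) path operate, relief of allylic 1,3-strain between C6 and the quaternary C12 both place C6 cis to the C9 carbonyl (7Z); the C7 mesylate should leave far more readily than the C12 acetate, whose loss would give an antiaromatic cyclopentadienone.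

**Compound list**
1 | pent-1-en-4-yne | C=CCC#C | starting material
2 | N-methoxy-N-methylacetamide | CC(=O)N(C)OC | starting material
3 | lithium pent-4-en-1-yn-1-ide (formed in the flask) | [Li]C#CCC=C | intermediate
4 | hept-6-en-3-yn-2-one | CC(=O)C#CCC=C | intermediate
5 | (Z)-6-oxohepta-1,4-dien-4-yl acetate | CC(=O)/C=C(/CC=C)OC(C)=O | intermediate
6 | (Z)-6-[(triisopropylsilyl)oxy]hepta-1,4,6-trien-4-yl acetate | C=C(O[Si](C(C)C)(C(C)C)C(C)C)/C=C(/CC=C)OC(C)=O | intermediate
7 | (Z)-1-[2,2-dibromo-1-[(triisopropylsilyl)oxy]cyclopropyl]penta-1,4-dien-2-yl acetate, racemic at the cyclopropane carbon | BrC1(Br)CC1(O[Si](C(C)C)(C(C)C)C(C)C)/C=C(/CC=C)OC(C)=O | intermediate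
8 | (4Z)-5-acetoxy-2-bromo-3-[(triisopropylsilyl)oxy]octa-1,4,7-trien-3-ylium, ion-paired with the chiral anion (formed in the flask) | C=C(Br)C(=[O+][Si](C(C)C)(C(C)C)C(C)C)/C=C(/CC=C)OC(C)=O | intermediate
9 | (S)-1-allyl-3-bromo-4-[(triisopropylsilyl)oxy]cyclopenta-2,4-dien-1-yl acetate (formed in the flask) | C=CC[C@@]1(OC(C)=O)C=C(Br)C(O[Si](C(C)C)(C(C)C)C(C)C)=C1 | intermediate
10 | (S)-1-allyl-3-bromo-4-oxocyclopent-2-en-1-yl acetate | C=CC[C@@]1(OC(C)=O)C=C(Br)C(=O)C1 | intermediate
11 | hept-1-ene | C=CCCCCC | starting material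
12 | (S)-3-bromo-1-[(Z)-oct-2-en-1-yl]-4-oxocyclopent-2-en-1-yl acetate | CCCCC/C=C\C[C@@]1(OC(C)=O)C=C(Br)C(=O)C1 | intermediate
13 | methyl hex-5-enoate | C=CCCCC(=O)OC | starting material
14 | (E)-but-2-enal | C/C=C/C=O | starting material
15 | methyl (E)-7-oxohept-5-enoate | O=C/C=C/CCCC(=O)OC | intermediate
16 | (S)-3-bromo-4-[(dibutylboranyl)oxy]-1-[(Z)-oct-2-en-1-yl]cyclopenta-2,4-dien-1-yl acetate (formed in the flask) | CCCCC/C=C\C[C@@]1(OC(C)=O)C=C(Br)C(OB(CCCC)CCCC)=C1 | intermediate
17 | methyl (5E,7S)-7-[(1R,5S)-5-acetoxy-3-bromo-5-[(Z)-oct-2-en-1-yl]-2-oxocyclopent-3-en-1-yl]-7-hydroxyhept-5-enoate, C7/C8 anti, side chain trans to the octenyl group | CCCCC/C=C\C[C@@]1(OC(C)=O)C=C(Br)C(=O)[C@@H]1[C@@H](O)/C=C/CCCC(=O)OC | intermediate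
18 | methyl (5E,7S)-7-[(1R,5S)-5-acetoxy-3-bromo-5-[(Z)-oct-2-en-1-yl]-2-oxocyclopent-3-en-1-yl]-7-[(methylsulfonyl)oxy]hept-5-enoate (formed in the flask) | CCCCC/C=C\C[C@@]1(OC(C)=O)C=C(Br)C(=O)[C@@H]1[C@@H](OS(C)(=O)=O)/C=C/CCCC(=O)OC | intermediate
19 | methyl (5E,7Z)-7-[(5R)-5-acetoxy-3-bromo-5-[(Z)-oct-2-en-1-yl]-2-oxocyclopent-3-en-1-ylidene]hept-5-enoate, i.e. methyl (5E,7Z,12R,14Z)-12-acetoxy-10-bromo-9-oxoprosta-5,7,10,14-tetraen-1-oate | CCCCC/C=C\C[C@@]1(OC(C)=O)C=C(Br)C(=O)/C1=C\C=C\CCCC(=O)OC | target

Total step count: 9. Longest linear sequence: 8 steps (steps 1 to 6, 8 and 9; step 7 makes the C1–C7 aldehyde).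

**Steps most likely to fail**

Step 5. The ion pair may discriminate too weakly between the two senses of conrotation, so that 10 would form with low enantiomeric purity. Fallback: from 7, the established racemic silver-assisted cascade (AgBF4, 1.5 equiv, CH2Cl2/MeCN, 23 °C; then HF·pyridine) should give racemic 1-allyl-3-bromo-4-oxocyclopent-2-en-1-yl acetate F1. Preparative chromatography on a cellulose tris(3,5-dimethylphenylcarbamate) phase then separates the enantiomers; (R)-1-allyl-3-bromo-4-oxocyclopent-2-en-1-yl acetate F2 is set aside, and the (S)-enantiomer is 10, where the route is rejoined.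

Step 9. If the mesylate collapses through a long-lived enolate without conformational bias, geometric control at C7=C8 is lost and the 7E isomer would form beside 19. Fallback: from 12, soft enolisation (TMSOTf, Et3N, CH2Cl2, −78 °C) should give (S)-3-bromo-1-[(Z)-oct-2-en-1-yl]-4-[(trimethylsilyl)oxy]cyclopenta-2,4-dien-1-yl acetate F3. Its fluoride-promoted aldol addition to 15 (TASF, 10 mol %, THF, −78 °C) runs through an open transition state and is syn-selective whatever the enol silane geometry, and should give methyl (5E,7R)-7-[(1R,5S)-5-acetoxy-3-bromo-5-[(Z)-oct-2-en-1-yl]-2-oxocyclopent-3-en-1-yl]-7-[(trimethylsilyl)oxy]hept-5-enoate F4. Dilute acid work-up frees the C7/C8 syn aldol, methyl (5E,7R)-7-[(1R,5S)-5-acetoxy-3-bromo-5-[(Z)-oct-2-en-1-yl]-2-oxocyclopent-3-en-1-yl]-7-hydroxyhept-5-enoate F5. Stereospecific syn dehydration with DCC and catalytic CuCl (Et2O, 23 °C) then leads to 19, since the syn aldol/syn elimination pair gives the same 7Z geometry as the anti/anti pair.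

Step 6. Turnover may be slow at the allyl group next to the quaternary carbon, and secondary metathesis may erode the Z selectivity. Fallback: from 10, ozonolysis of the terminal alkene only (O3, CH2Cl2, −78 °C, Sudan red end point; then Ph3P) should give (S)-3-bromo-4-oxo-1-(2-oxoethyl)cyclopent-2-en-1-yl acetate F6. A Z-selective Wittig reaction with the unstabilised ylide from hexyltriphenylphosphonium bromide (NaHMDS, THF, −78 °C) then returns to 12.

**Further compounds**
F1 | step 5 | racemic 1-allyl-3-bromo-4-oxocyclopent-2-en-1-yl acetate | C=CCC1(OC(C)=O)C=C(Br)C(=O)C1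
F2 | step 5 | (R)-1-allyl-3-bromo-4-oxocyclopent-2-en-1-yl acetate | C=CC[C@]1(OC(C)=O)C=C(Br)C(=O)C1
F3 | step 9 | (S)-3-bromo-1-[(Z)-oct-2-en-1-yl]-4-[(trimethylsilyl)oxy]cyclopenta-2,4-dien-1-yl acetate | CCCCC/C=C\C[C@@]1(OC(C)=O)C=C(Br)C(O[Si](C)(C)C)=C1
F4 | step 9 | methyl (5E,7R)-7-[(1R,5S)-5-acetoxy-3-bromo-5-[(Z)-oct-2-en-1-yl]-2-oxocyclopent-3-en-1-yl]-7-[(trimethylsilyl)oxy]hept-5-enoate | CCCCC/C=C\C[C@@]1(OC(C)=O)C=C(Br)C(=O)[C@@H]1[C@H](O[Si](C)(C)C)/C=C/CCCC(=O)OC
F5 | step 9 | methyl (5E,7R)-7-[(1R,5S)-5-acetoxy-3-bromo-5-[(Z)-oct-2-en-1-yl]-2-oxocyclopent-3-en-1-yl]-7-hydroxyhept-5-enoate (C7/C8 syn) | CCCCC/C=C\C[C@@]1(OC(C)=O)C=C(Br)C(=O)[C@@H]1[C@H](O)/C=C/CCCC(=O)OC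
F6 | step 6 | (S)-3-bromo-4-oxo-1-(2-oxoethyl)cyclopent-2-en-1-yl acetate | O=CC[C@@]1(OC(C)=O)C=C(Br)C(=O)C1
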